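**Retrosynthetic overview**
1. Target 36 ⇐ CBS reduction of enone 35 ⇐ SmI2 ketyl–olefin radical cyclisation of keto dienone 34 (C18–C19 bond; the cyclopentanol ring is closed last).
2. 34 ⇐ Stork–Danheiser union (C13–C14) of the alkyllithium from rings A/B chloride 31 with cycloheptadienone vinylogous ester 14.
3. 14 ⇐ ring-closing metathesis (seven-membered ring) ⇐ aldol of pent-1-en-3-one with aldehyde 8 ⇐ Ir-catalysed asymmetric allylation (sets C22).
4. 31 ⇐ MeMgBr addition (C10) ⇐ 7-endo epoxide opening (oxepane) ⇐ anti conjugate addition/enolate alkylation on enone 19 ⇐ Shi epoxidation of the deconjugated ketal of 3-methylcyclohexenone.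
5. Ring order: cyclohexane (from 15) → oxepane; cycloheptene (metathesis) → cyclopentane (radical step).

Assumption: the SMILES is taken as drawn (3S,6R,7R,10S,11R,16S,18R,19R,22R); atom labels follow squalene-type numbering: C2 (CMe2–O), C3 (CHOH), C6 (C–Me, ring fusion), C7 (CH–O), C10 (C(OH)Me), C11, C12–C13 (linker), C14=C15, C16 (CHOH), C17, C18/C22 (ring fusion), C19 (C(OH)Me), C23 (CMe2).

**Route**

Step 1
Reactants: 1 hex-5-en-2-one
Product: 2 2-(but-3-en-1-yl)-2-methyl-1,3-dioxolane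
Conditions: HOCH2CH2OH, p-TsOH (cat.), benzene, reflux (Dean–Stark)
Reagents that add atoms: ethylene glycol, OCCO
Why: Acid-catalysed ketalisation masks the methyl ketone that later becomes C19 so that it survives the hydride, enolate and organolithium steps.

Step 2
Reactants: 2 2-(but-3-en-1-yl)-2-methyl-1,3-dioxolane; 3 allyl methyl carbonate
Product: 4 (E)-methyl 5-(2-methyl-1,3-dioxolan-2-yl)pent-2-en-1-yl carbonate
Conditions: 3 (3 equiv), second-generation Grubbs catalyst (3 mol %), CH2Cl2, 40 °C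
Reagents that add atoms: none
Why: Olefin cross-metathesis of two terminal alkenes with excess carbonate gives the linear (E)-allylic carbonate needed as the π-allyl precursor.

Step 3
Reactants: 4 (E)-allylic carbonate; 5 methyl isobutyrate
Product: 7 methyl (3R)-2,2-dimethyl-3-[2-(2-methyl-1,3-dioxolan-2-yl)ethyl]pent-4-enoate, via silyl ketene acetal 6 (not isolated)
Conditions: 5, LiN(i-Pr)2, Me3SiCl, THF, −78 °C → rt, volatiles removed, pentane filtration; then 4, [Ir(cod)Cl]2 (2 mol %), (Sa,S,S)-O,O′-(1,1′-binaphthyl-2,2′-diyl)-N,N-bis(1-phenylethyl)phosphoramidite (4 mol %), n-PrNH2 (activation), THF, 35 °C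
Reagents that add atoms: none
Why: Ir-catalysed asymmetric allylic alkylation, in which the silyl ketene acetal attacks the substituted terminus of the allyl-iridium intermediate, forms the C22–C23 bond next to the gem-dimethyl quaternary carbon and sets C22 as R under ligand control (the ligand antipode would give the enantiomer).

Step 4
Reactants: 7 methyl (3R)-2,2-dimethyl-3-[2-(2-methyl-1,3-dioxolan-2-yl)ethyl]pent-4-enoate
Product: 8 (3R)-2,2-dimethyl-3-[2-(2-methyl-1,3-dioxolan-2-yl)ethyl]pent-4-enal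
Conditions: i-Bu2AlH (1.1 equiv), CH2Cl2, −78 °C; aq. potassium sodium tartrate
Reagents that add atoms: none
Why: Partial reduction of the neopentyl ester with i-Bu2AlH stops at the stable tetrahedral aluminium hemiacetal, which releases the aldehyde on work-up.

Step 5
Reactants: 8 aldehyde; 9 pent-1-en-3-one
Product: 11 (7R)-5-hydroxy-4,6,6-trimethyl-7-[2-(2-methyl-1,3-dioxolan-2-yl)ethyl]nona-1,8-dien-3-one (mixture at C4 and C5), via lithium penta-1,3-dien-3-olate 10 (not isolated)
Conditions: 9, LiN(i-Pr)2, THF, −78 °C; then 8, −78 °C; aq. NH4Cl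
Reagents that add atoms: none
Why: Kinetic alpha-prime deprotonation of the vinyl ketone and aldol addition to the non-enolisable aldehyde install C15–C17 with both terminal olefins in place, and the two new centres are left uncontrolled because both become sp2 later.

Step 6
Reactants: 11 aldol adduct
Product: 12 (4R)-6-hydroxy-5,5,7-trimethyl-4-[2-(2-methyl-1,3-dioxolan-2-yl)ethyl]cyclohept-2-en-1-one (mixture at C6 and C7)
Conditions: second-generation Grubbs catalyst (5 mol %), CH2Cl2 (5 mM), 40 °C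
Reagents that add atoms: none
Why: Ring-closing metathesis of the vinyl ketone with the C22 vinyl group closes the seven-membered ring as a (necessarily Z) cycloheptenone, helped by the gem-dimethyl effect.

Step 7
Reactants: 12 hydroxy cycloheptenone
Product: 13 (6R)-2,7,7-trimethyl-6-[2-(2-methyl-1,3-dioxolan-2-yl)ethyl]cyclohept-4-ene-1,3-dione
Conditions: Dess–Martin periodinane, CH2Cl2, rt
Reagents that add atoms: none
Why: Dess–Martin oxidation of the beta-hydroxy ketone gives the enolised 1,3-diketone without touching the acetal or the enone.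

Step 8
Reactants: 13 ene-1,3-dione
Product: 14 (6R)-3-methoxy-2,7,7-trimethyl-6-[2-(2-methyl-1,3-dioxolan-2-yl)ethyl]cyclohepta-2,4-dien-1-one
Conditions: (MeO)2SO2, K2CO3, acetone, reflux
Reagents that add atoms: dimethyl sulfate, COS(=O)(=O)OC
Why: O-alkylation of the vinylogous acid (vinylogous ester formation) occurs at the less hindered oxygen remote from the gem-dimethyl group, giving the linearly conjugated dienone ether and leaving the hindered C14 carbonyl free for the Stork–Danheiser step.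

Step 9
Reactants: 15 3-methylcyclohex-2-en-1-one
Product: 16 7-methyl-1,4-dioxaspiro[4.5]dec-7-ene
Conditions: HOCH2CH2OH, p-TsOH (cat.), benzene, reflux (Dean–Stark)
Reagents that add atoms: ethylene glycol, OCCO
Why: Ketalisation of the enone under acid catalysis moves the double bond out of conjugation (deconjugative ketalisation), giving the beta,gamma-unsaturated ketal with a trisubstituted ring olefin.

Step 10
Reactants: 16 7-methyl-1,4-dioxaspiro[4.5]dec-7-ene
Product: 17 (1S,6R)-1-methyl-7-oxabicyclo[4.1.0]heptan-3-one ethylene ketal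
Conditions: D-fructose-derived Shi ketone (30 mol %), KHSO5 (as 2KHSO5·KHSO4·K2SO4), K2CO3, Bu4NHSO4, MeCN/CH2(OMe)2/aq. buffer, 0 °C
Reagents that add atoms: potassium peroxymonosulfate (KHSO5), [K+].[O-]S(=O)(=O)OO
Why: Shi asymmetric epoxidation, in which the chiral dioxirane epoxidises the trisubstituted olefin through the spiro transition state, gives the (1S,6R)-epoxide and so fixes the future C7 (R) oxygen stereocentre.

Step 11
Reactants: 17 epoxy ketal
Product: 19 (4R)-4-(tert-butyldimethylsilyloxy)-3-methylcyclohex-2-en-1-one, via (4R)-4-hydroxy-3-methylcyclohex-2-en-1-one 18 (not isolated)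
Conditions: p-TsOH·H2O (cat.), acetone/H2O, rt; concentrate; then t-BuMe2SiCl, imidazole, DMF, rt
Reagents that add atoms: water, O; tert-butyldimethylsilyl chloride, CC(C)(C)[Si](C)(C)Cl
Why: Acetal hydrolysis then beta-elimination (vinylogous opening of the beta,gamma-epoxy ketone) gives the gamma-hydroxy enone with the C7–O bond untouched, and silylation turns the hydroxyl into the anti-directing group for the next step.

Step 12
Reactants: 19 silyloxy enone; 20 5-bromo-2-methylpent-2-ene; 21 2-chloroethanol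
Product: 26 (3R,4R)-4-(tert-butyldimethylsilyloxy)-2-(2-chloroethyl)-3-methyl-3-(4-methylpent-3-en-1-yl)cyclohexan-1-one (C2 epimers), via (4-methylpent-3-en-1-yl)magnesium bromide 22 (not isolated), via trimethylsilyl enol ether 23 (not isolated), via lithium enolate 24 (not isolated), via 2-chloroethyl triflate 25 (not isolated)
Conditions: 20, Mg, THF; then 19, CuBr·SMe2 (10 mol %), Me3SiCl, HMPA, THF, −78 °C; hexane filtration; MeLi, THF, 0 °C; then 25 (from 21, Tf2O, 2,6-lutidine, CH2Cl2, −78 °C), −78 → −20 °C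
Reagents that add atoms: none
Why: In this three-component coupling the Cu-catalysed conjugate addition of the homoprenyl Grignard reagent occurs anti to the C7 silyloxy group (sets the C6 quaternary centre as R), and the regiodefined enolate, regenerated from its silyl enol ether with MeLi, is C-alkylated by the triflate only at C11 (enolate alkylation; C11 is corrected thermodynamically in step 14).

Step 13
Reactants: 26 chloroethyl ketone
Product: 27 (3R,4R)-4-(tert-butyldimethylsilyloxy)-2-(2-chloroethyl)-3-{2-[(2S)-3,3-dimethyloxiran-2-yl]ethyl}-3-methylcyclohexan-1-one (C2 epimers)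
Conditions: L-fructose-derived (enantiomeric) Shi ketone (30 mol %), KHSO5 (as 2KHSO5·KHSO4·K2SO4), K2CO3, Bu4NHSO4, MeCN/CH2(OMe)2/aq. buffer, 0 °C
Reagents that add atoms: potassium peroxymonosulfate (KHSO5), [K+].[O-]S(=O)(=O)OO
Why: Shi asymmetric epoxidation with the enantiomeric ketone is selective for the electron-rich trisubstituted side-chain olefin and sets C3 as S under catalyst control.

Step 14
Reactants: 27 epoxy silyl ether
Product: 29 (3S,5aR,6R,9aR)-6-(2-chloroethyl)-3-hydroxy-2,2,5a-trimethyloctahydro-1-benzoxepin-7(2H)-one, via epoxy alcohol 28 (not isolated)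
Conditions: Bu4NF, AcOH, THF, rt; then (+)-camphorsulfonic acid (0.3 equiv), CH2Cl2, 0 °C → rt, 16 h
Reagents that add atoms: none
Why: After fluoride desilylation, acid-catalysed intramolecular epoxide opening lets the equatorial C7 hydroxyl attack the tertiary epoxide carbon C2 (7-endo, Markovnikov) with the C3–O bond and its S configuration retained, giving the trans-fused oxepane, while the acid equilibrates C11 through the enol to the equatorial (R) epimer.

Step 15
Reactants: 29 bicyclic keto chloride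
Product: 31 bis(triethylsilyl) ether of (3S,5aR,6R,7S,9aR)-6-(2-chloroethyl)-2,2,5a,7-tetramethyldecahydro-1-benzoxepine-3,7-diol, via diol 30 (not isolated)
Conditions: MeMgBr (3 equiv), Et2O/THF, −78 → 0 °C; aq. NH4Cl; then Et3SiOTf, 2,6-lutidine, CH2Cl2, −78 → 0 °C
Reagents that add atoms: methylmagnesium bromide, C[Mg]Br; triethylsilyl trifluoromethanesulfonate, CC[Si](CC)(CC)OS(=O)(=O)C(F)(F)F
Why: In this Grignard 1,2-addition the axial C6 methyl blocks axial approach, so the methyl group enters equatorially and the C10 hydroxyl ends axial (10S), and both hydroxyls are then silylated so that the chloride can be lithiated.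

Step 16
Reactants: 31 bis-silyl chloride; 14 vinylogous ester
Product: 34 (5R)-3-{2-[(3S,5aR,6R,7S,9aR)-3,7-dihydroxy-2,2,5a,7-tetramethyldecahydro-1-benzoxepin-6-yl]ethyl}-2,4,4-trimethyl-5-(3-oxobutyl)cyclohepta-2,6-dien-1-one, via alkyllithium 32 (not isolated), via lithium alkoxide adduct 33 (not isolated)
Conditions: Li (granular), 4,4′-di-tert-butylbiphenyl (10 mol %), THF, −78 °C, cannula-filtered from excess Li; then 14, −78 → −30 °C; then 2 M HCl, THF, rt
Reagents that add atoms: water, O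
Why: Arene-catalysed reductive lithiation of the primary chloride is followed by a Stork–Danheiser sequence, 1,2-addition to the hindered C14 carbonyl and acidic transposition (enol ether hydrolysis and dehydration), which gives the cross-conjugated dienone while the same acid removes both silyl ethers and the dioxolane.

Step 17
Reactants: 34 keto dienone
Product: 35 (1R,3aR,8aR)-5-{2-[(3S,5aR,6R,7S,9aR)-3,7-dihydroxy-2,2,5a,7-tetramethyldecahydro-1-benzoxepin-6-yl]ethyl}-1-hydroxy-1,4,4,6-tetramethyl-2,3,3a,4,8,8a-hexahydroazulen-7(1H)-one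
Conditions: SmI2 (2.5 equiv), HMPA (10 equiv), t-BuOH (2 equiv), THF, −78 → −40 °C
Reagents that add atoms: none
Why: In this SmI2 ketyl–olefin radical cyclisation (5-exo) one-electron reduction gives a ketyl/dienone radical anion that forms the C18–C19 bond on the face of the C22 tether (cis ring fusion, 18R) with the bulky samarium-bound oxygen anti to C17 (19R), and the samarium enolate is protonated back to the C14=C15 enone.

Step 18
Reactants: 35 hydroazulenone
Product: 36 (1R,3aR,7S,8aR)-5-{2-[(3S,5aR,6R,7S,9aR)-3,7-dihydroxy-2,2,5a,7-tetramethyldecahydro-1-benzoxepin-6-yl]ethyl}-1,4,4,6-tetramethyl-1,2,3,3a,4,7,8,8a-octahydroazulene-1,7-diol (target)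
Conditions: (R)-2-methyl-CBS-oxazaborolidine (1.0 equiv), BH3·SMe2, THF, −30 °C; MeOH
Reagents that add atoms: none
Why: In this Corey–Bakshi–Shibata reduction the (R)-oxazaborolidine delivers hydride with the substituted enone carbon as the large group, which coincides with attack on the convex face of the cis-fused bicycle, giving the 16S allylic alcohol.

**Compound list**
1 | hex-5-en-2-one | CC(=O)CCC=C | starting material
2 | 2-(but-3-en-1-yl)-2-methyl-1,3-dioxolane | CC1(CCC=C)OCCO1 | intermediate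
3 | allyl methyl carbonate | C=CCOC(=O)OC | starting material
4 | (E)-methyl 5-(2-methyl-1,3-dioxolan-2-yl)pent-2-en-1-yl carbonate | COC(=O)OC/C=C/CCC1(C)OCCO1 | intermediate
5 | methyl isobutyrate | COC(=O)C(C)C | starting material
6 | (1-methoxy-2-methylprop-1-enyloxy)trimethylsilane | COC(=C(C)C)O[Si](C)(C)C | intermediate
7 | methyl (3R)-2,2-dimethyl-3-[2-(2-methyl-1,3-dioxolan-2-yl)ethyl]pent-4-enoate | COC(=O)C(C)(C)[C@@H](C=C)CCC1(C)OCCO1 | intermediate
8 | (3R)-2,2-dimethyl-3-[2-(2-methyl-1,3-dioxolan-2-yl)ethyl]pent-4-enal | O=CC(C)(C)[C@@H](C=C)CCC1(C)OCCO1 | intermediate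
9 | pent-1-en-3-one | CCC(=O)C=C | starting material
10 | lithium penta-1,3-dien-3-olate | [Li]OC(=CC)C=C | intermediate
11 | (7R)-5-hydroxy-4,6,6-trimethyl-7-[2-(2-methyl-1,3-dioxolan-2-yl)ethyl]nona-1,8-dien-3-one (mixture at C4, C5) | C=CC(=O)C(C)C(O)C(C)(C)[C@@H](C=C)CCC1(C)OCCO1 | intermediate
12 | (4R)-6-hydroxy-5,5,7-trimethyl-4-[2-(2-methyl-1,3-dioxolan-2-yl)ethyl]cyclohept-2-en-1-one (mixture at C6, C7) | CC1C(O)C(C)(C)[C@H](CCC2(C)OCCO2)C=CC1=O | intermediate
13 | (6R)-2,7,7-trimethyl-6-[2-(2-methyl-1,3-dioxolan-2-yl)ethyl]cyclohept-4-ene-1,3-dione | CC1C(=O)C(C)(C)[C@H](CCC2(C)OCCO2)C=CC1=O | intermediate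
14 | (6R)-3-methoxy-2,7,7-trimethyl-6-[2-(2-methyl-1,3-dioxolan-2-yl)ethyl]cyclohepta-2,4-dien-1-one | COC1=C(C)C(=O)C(C)(C)[C@H](CCC2(C)OCCO2)C=C1 | intermediate
15 | 3-methylcyclohex-2-en-1-one | CC1=CC(=O)CCC1 | starting material
16 | 7-methyl-1,4-dioxaspiro[4.5]dec-7-ene | CC1=CCCC2(C1)OCCO2 | intermediate
17 | (1S,6R)-1-methyl-7-oxabicyclo[4.1.0]heptan-3-one ethylene ketal | C[C@]12CC3(CC[C@H]1O2)OCCO3 | intermediate
18 | (4R)-4-hydroxy-3-methylcyclohex-2-en-1-one | CC1=CC(=O)CC[C@H]1O | intermediate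
19 | (4R)-4-(tert-butyldimethylsilyloxy)-3-methylcyclohex-2-en-1-one | CC1=CC(=O)CC[C@H]1O[Si](C)(C)C(C)(C)C | intermediate
20 | 5-bromo-2-methylpent-2-ene | CC(C)=CCCBr | starting material
21 | 2-chloroethanol | OCCCl | starting material
22 | (4-methylpent-3-en-1-yl)magnesium bromide | CC(C)=CCC[Mg]Br | intermediate
23 | (3R,4R)-4-(tert-butyldimethylsilyloxy)-3-methyl-3-(4-methylpent-3-en-1-yl)-1-(trimethylsilyloxy)cyclohex-1-ene | C[Si](C)(C)OC1=C[C@@](C)(CCC=C(C)C)[C@H](O[Si](C)(C)C(C)(C)C)CC1 | intermediate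
24 | lithium enolate corresponding to 23 | [Li]OC1=C[C@@](C)(CCC=C(C)C)[C@H](O[Si](C)(C)C(C)(C)C)CC1 | intermediate
25 | 2-chloroethyl trifluoromethanesulfonate | ClCCOS(=O)(=O)C(F)(F)F | intermediate
26 | (3R,4R)-4-(tert-butyldimethylsilyloxy)-2-(2-chloroethyl)-3-methyl-3-(4-methylpent-3-en-1-yl)cyclohexan-1-one (C2 epimers) | ClCCC1[C@@](C)(CCC=C(C)C)[C@H](O[Si](C)(C)C(C)(C)C)CCC1=O | intermediate
27 | (3R,4R)-4-(tert-butyldimethylsilyloxy)-2-(2-chloroethyl)-3-{2-[(2S)-3,3-dimethyloxiran-2-yl]ethyl}-3-methylcyclohexan-1-one (C2 epimers) | ClCCC1[C@@](C)(CC[C@@H]2OC2(C)C)[C@H](O[Si](C)(C)C(C)(C)C)CCC1=O | intermediate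
28 | (3R,4R)-2-(2-chloroethyl)-3-{2-[(2S)-3,3-dimethyloxiran-2-yl]ethyl}-4-hydroxy-3-methylcyclohexan-1-one (C2 epimers) | ClCCC1[C@@](C)(CC[C@@H]2OC2(C)C)[C@H](O)CCC1=O | intermediate
29 | (3S,5aR,6R,9aR)-6-(2-chloroethyl)-3-hydroxy-2,2,5a-trimethyloctahydro-1-benzoxepin-7(2H)-one | ClCC[C@@H]2[C@@]3(C)CC[C@H](O)C(C)(C)O[C@@H]3CCC2=O | intermediate
30 | (3S,5aR,6R,7S,9aR)-6-(2-chloroethyl)-2,2,5a,7-tetramethyldecahydro-1-benzoxepine-3,7-diol | ClCC[C@@H]2[C@@]3(C)CC[C@H](O)C(C)(C)O[C@@H]3CC[C@]2(C)O | intermediate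
31 | 3,7-bis(triethylsilyl) ether of 30 | ClCC[C@@H]2[C@@]3(C)CC[C@H](O[Si](CC)(CC)CC)C(C)(C)O[C@@H]3CC[C@]2(C)O[Si](CC)(CC)CC | intermediate
32 | alkyllithium from 31 (Li in place of Cl) | [Li]CC[C@@H]2[C@@]3(C)CC[C@H](O[Si](CC)(CC)CC)C(C)(C)O[C@@H]3CC[C@]2(C)O[Si](CC)(CC)CC | intermediate
33 | lithium alkoxide from 1,2-addition of 32 to the C14 carbonyl of 14 (mixture at C14) | COC1=C(C)C(O[Li])(CC[C@@H]2[C@@]3(C)CC[C@H](O[Si](CC)(CC)CC)C(C)(C)O[C@@H]3CC[C@]2(C)O[Si](CC)(CC)CC)C(C)(C)[C@H](CCC2(C)OCCO2)C=C1 | intermediate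
34 | (5R)-3-{2-[(3S,5aR,6R,7S,9aR)-3,7-dihydroxy-2,2,5a,7-tetramethyldecahydro-1-benzoxepin-6-yl]ethyl}-2,4,4-trimethyl-5-(3-oxobutyl)cyclohepta-2,6-dien-1-one | CC1=C(CC[C@@H]2[C@@]3(C)CC[C@H](O)C(C)(C)O[C@@H]3CC[C@]2(C)O)C(C)(C)[C@H](CCC(C)=O)C=CC1=O | intermediate
35 | (1R,3aR,8aR)-5-{2-[(3S,5aR,6R,7S,9aR)-3,7-dihydroxy-2,2,5a,7-tetramethyldecahydro-1-benzoxepin-6-yl]ethyl}-1-hydroxy-1,4,4,6-tetramethyl-2,3,3a,4,8,8a-hexahydroazulen-7(1H)-one (cis-fused) | CC1=C(CC[C@@H]2[C@@]3(C)CC[C@H](O)C(C)(C)O[C@@H]3CC[C@]2(C)O)C(C)(C)[C@@H]2CC[C@@](C)(O)[C@@H]2CC1=O | intermediate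
36 | (1R,3aR,7S,8aR)-5-{2-[(3S,5aR,6R,7S,9aR)-3,7-dihydroxy-2,2,5a,7-tetramethyldecahydro-1-benzoxepin-6-yl]ethyl}-1,4,4,6-tetramethyl-1,2,3,3a,4,7,8,8a-octahydroazulene-1,7-diol | CC1=C(CC[C@@H]2[C@@]3(C)CC[C@H](O)C(C)(C)O[C@@H]3CC[C@]2(C)O)C(C)(C)[C@@H]2CC[C@@](C)(O)[C@@H]2C[C@@H]1O | target

**Step count**
Total: 18 steps. Longest linear sequence: 11 steps (steps 1–8, then 16–18); the rings A/B branch is steps 9–15.

**Steps most likely to fail, with fallbacks**

Step 17 (late-stage ketyl–olefin ring closure on the fully assembled dienone; simple reduction or dimerisation of the dienone could compete). Fallback: move the radical ring closure ahead of the fragment union. Setting out from 14, the dioxolane alone is cleaved (pyridinium p-toluenesulfonate, wet acetone) to give (6R)-3-methoxy-2,7,7-trimethyl-6-(3-oxobutyl)cyclohepta-2,4-dien-1-one F1. SmI2/HMPA/t-BuOH then closes the cyclopentanol on this simpler dienone, giving the cis-fused bicyclic vinylogous ester F2, which is silylated with Et3SiOTf to its triethylsilyl ether F3. Addition of alkyllithium 32 to F3 followed by the same HCl work-up comes back to the route at 35.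

Step 14 (7-endo epoxide opening; 6-exo attack at C3 to a tetrahydropyran is the competitor). Fallback: close the C2–O bond by radical–polar crossover hydroalkoxylation, which has no exo mode. Setting out from 27, Me3SiOTf/2,6-lutidine then DBU isomerises the epoxide to the allylic silyl ether F4 (C3–O bond untouched), and Bu4NF frees the enediol F5. Co(salen), N-fluoro-2,4,6-trimethylpyridinium triflate and PhSiH3 then generate the tertiary C2 radical/cation, which is captured by the C7 hydroxyl to form the oxepane; a short camphorsulfonic acid equilibration at C11 comes back to the route at 29.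

Step 12 (C-alkylation of the hindered enolate beside the quaternary carbon with the triflate). Fallback: use allyl iodide as a more forgiving electrophile and trim the allyl group later. Setting out from silyl enol ether 23, MeLi then allyl iodide give the allyl ketone F6. The same epoxidation gives the epoxide F7, and the same desilylation/acid cyclisation gives the bicyclic allyl ketone F8. MeMgBr then Et3SiOTf give the bis(triethylsilyl) ether F9, ozonolysis with NaBH4 work-up gives the primary alcohol F10, and PPh3/CCl4 comes back to the route at 31.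

**Further compounds**
F1 | step 17 | (6R)-3-methoxy-2,7,7-trimethyl-6-(3-oxobutyl)cyclohepta-2,4-dien-1-one | COC1=C(C)C(=O)C(C)(C)[C@H](CCC(C)=O)C=C1
F2 | step 17 | (1R,3aR,8aR)-1-hydroxy-7-methoxy-1,4,4,6-tetramethyl-2,3,3a,4,8,8a-hexahydroazulen-5(1H)-one | COC1=C(C)C(=O)C(C)(C)[C@@H]2CC[C@@](C)(O)[C@@H]2C1
F3 | step 17 | triethylsilyl ether of F2 | COC1=C(C)C(=O)C(C)(C)[C@@H]2CC[C@@](C)(O[Si](CC)(CC)CC)[C@@H]2C1
F4 | step 14 | (3R,4R)-4-(tert-butyldimethylsilyloxy)-2-(2-chloroethyl)-3-methyl-3-[(3S)-4-methyl-3-(trimethylsilyloxy)pent-4-en-1-yl]cyclohexan-1-one (C2 epimers) | ClCCC1[C@@](C)(CC[C@H](O[Si](C)(C)C)C(C)=C)[C@H](O[Si](C)(C)C(C)(C)C)CCC1=O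
F5 | step 14 | (3R,4R)-2-(2-chloroethyl)-4-hydroxy-3-[(3S)-3-hydroxy-4-methylpent-4-en-1-yl]-3-methylcyclohexan-1-one (C2 epimers) | ClCCC1[C@@](C)(CC[C@H](O)C(C)=C)[C@H](O)CCC1=O
F6 | step 12 | (3R,4R)-2-allyl-4-(tert-butyldimethylsilyloxy)-3-methyl-3-(4-methylpent-3-en-1-yl)cyclohexan-1-one (C2 epimers) | C=CCC1[C@@](C)(CCC=C(C)C)[C@H](O[Si](C)(C)C(C)(C)C)CCC1=O
F7 | step 12 | (3R,4R)-2-allyl-4-(tert-butyldimethylsilyloxy)-3-{2-[(2S)-3,3-dimethyloxiran-2-yl]ethyl}-3-methylcyclohexan-1-one (C2 epimers) | C=CCC1[C@@](C)(CC[C@@H]2OC2(C)C)[C@H](O[Si](C)(C)C(C)(C)C)CCC1=O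
F8 | step 12 | (3S,5aR,6R,9aR)-6-allyl-3-hydroxy-2,2,5a-trimethyloctahydro-1-benzoxepin-7(2H)-one | C=CC[C@@H]2[C@@]3(C)CC[C@H](O)C(C)(C)O[C@@H]3CCC2=O
F9 | step 12 | 3,7-bis(triethylsilyl) ether of (3S,5aR,6R,7S,9aR)-6-allyl-2,2,5a,7-tetramethyldecahydro-1-benzoxepine-3,7-diol | C=CC[C@@H]2[C@@]3(C)CC[C@H](O[Si](CC)(CC)CC)C(C)(C)O[C@@H]3CC[C@]2(C)O[Si](CC)(CC)CC
F10 | step 12 | 2-[(3S,5aR,6R,7S,9aR)-2,2,5a,7-tetramethyl-3,7-bis(triethylsilyloxy)decahydro-1-benzoxepin-6-yl]ethanol | OCC[C@@H]2[C@@]3(C)CC[C@H](O[Si](CC)(CC)CC)C(C)(C)O[C@@H]3CC[C@]2(C)O[Si](CC)(CC)CC
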